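**Retrosynthetic overview**

- Ring B (the 5,6-dihydro-2H-pyran-2-one, O1 and C2 to C6) is opened last, at its lactone C2–O1 bond and its C3=C4 alkene. This calls for a Z-selective Horner–Wadsworth–Emmons olefination between a β-silyloxy aldehyde that carries ring C and an α-alkylated diaryl phosphonoacetate that carries ring A and the (E)-alkene (from dihydro-β-ionone by alkyne formation and zirconium-catalysed methylalumination).
- Ring C (the γ-butyrolactone, O1', C2'(=O), C3', C4', C5') is the key disconnection. Its O1'–C2'(=O) unit is one molecule of CO2 held between two CH2 groups (C3' and C5') that both hang on the methine C4'. Cutting C3'–C2' and C5'–O1' leaves CO2 and a 2-substituted propane-1,3-diyl unit, made as a 1-bromo-3-chloride: nickel-catalysed reductive carboxylation of the CH2Br arm and closure of the new carboxylate on the CH2Cl arm build the lactone in one operation.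
- Both stereocentres (C6 of ring B and C4' of ring C) come from one anti-selective iridium-catalysed carbonyl (hydroxymethyl)allylation; its CH2OH and vinyl arms become the CH2Cl and CH2Br arms.
- Order of ring formation: ring A is bought, ring C closes in step 6, ring B closes in step 13.

Key step: step 6

Remark: the bisphosphine antipode named in step 1 is assigned by analogy; if it should deliver the (2S,3S)-diol, the mirror-image ligand is used and nothing else changes. The phosphonate-bearing carbon of the olefination reagent made in step 11 is racemic, which is of no consequence because it becomes sp2 in step 12.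

**Route**

Step 1
Reactants: 1 3,3-diethoxypropan-1-ol; 2 4-ethenyl-1,3-dioxolan-2-one (racemic vinyl ethylene carbonate)
Product: 4 (2R,3R)-5,5-diethoxy-2-ethenylpentane-1,3-diol, via 3,3-diethoxypropanal 3 (not isolated)
Conditions: [Ir(cod)Cl]2 (2.5 mol %), (S)-SEGPHOS (5 mol %), 4-cyano-3-nitrobenzoic acid (10 mol %), K3PO4 (5 mol %), THF, 90 °C
Reagents that add atoms: none
Why: Krische-type iridium-catalysed transfer-hydrogenative carbonyl (hydroxymethyl)allylation: the alcohol is dehydrogenated to 3 at the metal, ionisation and decarboxylation of 2 give an (E)-σ-allyl iridium species that adds through a closed chair transition state, which sets the anti relationship of the two new stereocentres, while the bisphosphine sets their absolute configuration.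

Step 2
Reactants: 4 (2R,3R)-5,5-diethoxy-2-ethenylpentane-1,3-diol
Product: 5 (3S,4R)-3-(chloromethyl)-6,6-diethoxyhex-1-en-4-ol
Conditions: PPh3, N-chlorosuccinimide, THF, 0 °C to rt
Reagents that add atoms: N-chlorosuccinimide ClN1C(=O)CCC1=O
Why: Appel-type chlorination by the chlorophosphonium salt should be selective for the primary hydroxyl over the hindered secondary one and proceeds by SN2 at a non-stereogenic CH2, so that no stereocentre is touched.

Step 3
Reactants: 5 (3S,4R)-3-(chloromethyl)-6,6-diethoxyhex-1-en-4-ol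
Product: 6 tert-butyl{[(3S,4R)-3-(chloromethyl)-6,6-diethoxyhex-1-en-4-yl]oxy}dimethylsilane
Conditions: TBSCl, imidazole, DMF, rt
Reagents that add atoms: tert-butyldimethylsilyl chloride CC(C)(C)[Si](C)(C)Cl
Why: Standard silylation of a secondary alcohol; the silyl chloride is chosen over the triflate so that the diethyl acetal is not activated.

Step 4
Reactants: 6 tert-butyl{[(3S,4R)-3-(chloromethyl)-6,6-diethoxyhex-1-en-4-yl]oxy}dimethylsilane
Product: 8 (2S,3R)-3-[(tert-butyldimethylsilyl)oxy]-2-(chloromethyl)-5,5-diethoxypentan-1-ol, via α-branched aldehyde 7 (not isolated)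
Conditions: O3, CH2Cl2/MeOH (4:1), −78 °C; then NaBH4, −78 °C to 0 °C
Reagents that add atoms: ozone O=[O+][O-]
Why: Ozonolysis of the only alkene with reductive work-up shortens the vinyl arm by one carbon to CH2OH; aldehyde 7 is reduced cold before it can epimerise or lose HCl.

Step 5
Reactants: 8 (2S,3R)-3-[(tert-butyldimethylsilyl)oxy]-2-(chloromethyl)-5,5-diethoxypentan-1-ol
Product: 9 tert-butyl{[(2S,3R)-1-bromo-2-(chloromethyl)-5,5-diethoxypentan-3-yl]oxy}dimethylsilane
Conditions: CBr4, PPh3, imidazole, CH2Cl2, 0 °C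
Reagents that add atoms: carbon tetrabromide BrC(Br)(Br)Br
Why: Appel bromination of the primary alcohol (SN2 at CH2) gives the bromide arm that is to be carboxylated, chemically distinct from the chloride arm.

Step 6
Reactants: 9 tert-butyl{[(2S,3R)-1-bromo-2-(chloromethyl)-5,5-diethoxypentan-3-yl]oxy}dimethylsilane
Product: 11 (4R)-4-{(1R)-1-[(tert-butyldimethylsilyl)oxy]-3,3-diethoxypropyl}oxolan-2-one, via γ-chloro carboxylate 10 (not isolated)
Conditions: NiCl2·glyme (10 mol %), neocuproine (25 mol %), Mn powder (2.5 equiv), CO2 (1 atm), DMF, rt; then air, 60 °C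
Reagents that add atoms: carbon dioxide O=C=O
Why: Monovalent nickel, formed from NiCl2·glyme, the phenanthroline ligand and Mn, abstracts the bromine atom of the CH2Br arm of 9; the primary radical is recaptured at nickel and the alkylnickel inserts CO2, which forms the CH2–C(=O) bond and gives 10 as its manganese carboxylate. On warming, this carboxylate displaces the chloride of the other arm (SN2, 5-exo-tet), which forms the CH2–O bond and closes ring C. The closest known reaction types are the nickel-catalysed reductive carboxylation of unactivated primary alkyl bromides with CO2 at atmospheric pressure and the lactonisation of γ-halo carboxylates. No new stereocentre is formed: C4' was set in step 1, and its descriptor in ring C is decided only by which arm becomes CH2–CO and which becomes CH2–O, that is by the choice of Br against Cl made in steps 2 and 5. The step needs chemoselectivity for C–Br over C–Cl at nickel, secured by the far slower activation of primary alkyl chlorides at room temperature without halide additives, and it needs CO2 capture to outrun reductive 1,3-elimination to a cyclopropane, which the CO2 atmosphere and the absence of a free carbanion favour. The silyl ether and the acetal are inert to Mn, to the catalyst and to the carboxylate, and no alkene or carbonyl acceptor lies within reach of the transient radical.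

Step 7
Reactants: 11 (4R)-4-{(1R)-1-[(tert-butyldimethylsilyl)oxy]-3,3-diethoxypropyl}oxolan-2-one
Product: 12 (3R)-3-[(tert-butyldimethylsilyl)oxy]-3-[(3R)-5-oxooxolan-3-yl]propanal
Conditions: PPTS (cat.), acetone/H2O (20:1), 40 °C
Reagents that add atoms: water O
Why: Mild acid-catalysed hydrolysis of the acyclic diethyl acetal, which is far more labile than the secondary silyl ether and the lactone; the β-silyloxy aldehyde is used without purification.

Step 8
Reactants: 13 4-(2,6,6-trimethylcyclohex-1-en-1-yl)butan-2-one (dihydro-β-ionone)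
Product: 15 2-(but-3-yn-1-yl)-1,3,3-trimethylcyclohex-1-ene, via enol phosphate 14 (not isolated)
Conditions: LiN(iPr)2 (1.1 equiv), THF, −78 °C; ClP(O)(OEt)2, −78 °C to rt; then LiN(iPr)2 (2.3 equiv), −78 °C to rt
Reagents that add atoms: none
Why: Kinetic deprotonation of the methyl ketone at the methyl group, O-phosphorylation and base-induced elimination of the enol phosphate is the standard conversion of a methyl ketone into a terminal alkyne.

Step 9
Reactants: 15 2-(but-3-yn-1-yl)-1,3,3-trimethylcyclohex-1-ene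
Product: 18 (3E)-4-methyl-6-(2,6,6-trimethylcyclohex-1-en-1-yl)hex-3-en-1-ol, via alkenyldimethylalane 16 (not isolated), via lithium alkenylalanate 17 (not isolated)
Conditions: Me3Al (2 equiv), Cp2ZrCl2 (0.25 equiv), CH2Cl2, 0 °C to rt; then n-BuLi, THF, −78 °C; ethylene oxide, −78 °C to 0 °C; aqueous work-up
Reagents that add atoms: trimethylaluminium C[Al](C)C; ethylene oxide C1CO1
Why: Zirconium-catalysed methylalumination (Negishi carboalumination) adds methyl and aluminium syn across the terminal alkyne with aluminium at the terminus, which fixes the (E)-trisubstituted alkene, and the derived alanate opens ethylene oxide with retention of alkene geometry.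

Step 10
Reactants: 18 (3E)-4-methyl-6-(2,6,6-trimethylcyclohex-1-en-1-yl)hex-3-en-1-ol
Product: 19 2-[(3E)-6-iodo-3-methylhex-3-en-1-yl]-1,3,3-trimethylcyclohex-1-ene
Conditions: I2, PPh3, imidazole, CH2Cl2, 0 °C to rt
Reagents that add atoms: iodine [I][I]
Why: Appel-type iodination of a primary alcohol under neutral conditions that leave both alkenes untouched.

Step 11
Reactants: 19 2-[(3E)-6-iodo-3-methylhex-3-en-1-yl]-1,3,3-trimethylcyclohex-1-ene; 20 ethyl 2-[bis(2-methylphenoxy)phosphoryl]acetate
Product: 21 ethyl (5E)-2-[bis(2-methylphenoxy)phosphoryl]-6-methyl-8-(2,6,6-trimethylcyclohex-1-en-1-yl)oct-5-enoate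
Conditions: 20, NaH, DMSO, rt; then 19, rt to 40 °C
Reagents that add atoms: none
Why: C-alkylation of the sodium salt of a diaryl phosphonoacetate with a primary iodide in DMSO is the usual way to α-substituted Z-selective phosphonate reagents; the new stereocentre is racemic and disappears in step 12.

Step 12
Reactants: 12 (3R)-3-[(tert-butyldimethylsilyl)oxy]-3-[(3R)-5-oxooxolan-3-yl]propanal; 21 ethyl (5E)-2-[bis(2-methylphenoxy)phosphoryl]-6-methyl-8-(2,6,6-trimethylcyclohex-1-en-1-yl)oct-5-enoate
Product: 22 ethyl (2Z,5R)-5-[(tert-butyldimethylsilyl)oxy]-2-[(3E)-4-methyl-6-(2,6,6-trimethylcyclohex-1-en-1-yl)hex-3-en-1-yl]-5-[(3R)-5-oxooxolan-3-yl]pent-2-enoate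
Conditions: 21, NaH, THF, 0 °C; then 12, −78 °C to 0 °C
Reagents that add atoms: none
Why: Z-selective Horner–Wadsworth–Emmons olefination (Ando variant): the electron-poor diaryl phosphonate makes elimination from the kinetically formed adduct fast, which places the ester cis to the CH2 of the aldehyde partner as ring B requires.

Step 13
Reactants: 22 ethyl (2Z,5R)-5-[(tert-butyldimethylsilyl)oxy]-2-[(3E)-4-methyl-6-(2,6,6-trimethylcyclohex-1-en-1-yl)hex-3-en-1-yl]-5-[(3R)-5-oxooxolan-3-yl]pent-2-enoate
Product: 24 (6R)-3-[(3E)-4-methyl-6-(2,6,6-trimethylcyclohex-1-en-1-yl)hex-3-en-1-yl]-6-[(3R)-5-oxooxolan-3-yl]-5,6-dihydro-2H-pyran-2-one, via hydroxy ester 23 (not isolated)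
Conditions: HF·pyridine, pyridine, THF, 0 °C to rt; then PPTS (cat.), toluene, 60 °C
Reagents that add atoms: none
Why: Desilylation frees the C6 hydroxyl, which the (Z)-alkene holds next to the ester, and lactonisation (6-exo-trig acyl substitution) closes ring B; loss of ethanol makes this the thermodynamic sink even if the hydroxyl exchanges reversibly with the ring C lactone.

**Compound list**

1 | 3,3-diethoxypropan-1-ol | CCOC(OCC)CCO | starting material
2 | 4-ethenyl-1,3-dioxolan-2-one (racemic vinyl ethylene carbonate) | C=CC1COC(=O)O1 | starting material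
3 | 3,3-diethoxypropanal (not isolated) | CCOC(OCC)CC=O | intermediate
4 | (2R,3R)-5,5-diethoxy-2-ethenylpentane-1,3-diol | CCOC(OCC)C[C@@H](O)[C@@H](CO)C=C | intermediate
5 | (3S,4R)-3-(chloromethyl)-6,6-diethoxyhex-1-en-4-ol | CCOC(OCC)C[C@@H](O)[C@@H](CCl)C=C | intermediate
6 | tert-butyl{[(3S,4R)-3-(chloromethyl)-6,6-diethoxyhex-1-en-4-yl]oxy}dimethylsilane | CCOC(OCC)C[C@@H](O[Si](C)(C)C(C)(C)C)[C@@H](CCl)C=C | intermediate
7 | (2R,3R)-3-[(tert-butyldimethylsilyl)oxy]-2-(chloromethyl)-5,5-diethoxypentanal (not isolated) | CCOC(OCC)C[C@@H](O[Si](C)(C)C(C)(C)C)[C@@H](CCl)C=O | intermediate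
8 | (2S,3R)-3-[(tert-butyldimethylsilyl)oxy]-2-(chloromethyl)-5,5-diethoxypentan-1-ol | CCOC(OCC)C[C@@H](O[Si](C)(C)C(C)(C)C)[C@@H](CCl)CO | intermediate
9 | tert-butyl{[(2S,3R)-1-bromo-2-(chloromethyl)-5,5-diethoxypentan-3-yl]oxy}dimethylsilane | CCOC(OCC)C[C@@H](O[Si](C)(C)C(C)(C)C)[C@@H](CCl)CBr | intermediate
10 | (3S,4R)-4-[(tert-butyldimethylsilyl)oxy]-3-(chloromethyl)-6,6-diethoxyhexanoic acid (formed as its manganese carboxylate; not isolated) | CCOC(OCC)C[C@@H](O[Si](C)(C)C(C)(C)C)[C@@H](CCl)CC(=O)O | intermediate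
11 | (4R)-4-{(1R)-1-[(tert-butyldimethylsilyl)oxy]-3,3-diethoxypropyl}oxolan-2-one | CCOC(OCC)C[C@@H](O[Si](C)(C)C(C)(C)C)[C@H]1COC(=O)C1 | intermediate
12 | (3R)-3-[(tert-butyldimethylsilyl)oxy]-3-[(3R)-5-oxooxolan-3-yl]propanal | O=CC[C@@H](O[Si](C)(C)C(C)(C)C)[C@H]1COC(=O)C1 | intermediate
13 | 4-(2,6,6-trimethylcyclohex-1-en-1-yl)butan-2-one (dihydro-β-ionone) | CC(=O)CCC1=C(C)CCCC1(C)C | starting material
14 | diethyl 4-(2,6,6-trimethylcyclohex-1-en-1-yl)but-1-en-2-yl phosphate (not isolated) | C=C(CCC1=C(C)CCCC1(C)C)OP(=O)(OCC)OCC | intermediate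
15 | 2-(but-3-yn-1-yl)-1,3,3-trimethylcyclohex-1-ene | C#CCCC1=C(C)CCCC1(C)C | intermediate
16 | dimethyl[(1E)-2-methyl-4-(2,6,6-trimethylcyclohex-1-en-1-yl)but-1-en-1-yl]alane (not isolated) | CC1=C(CC/C(C)=C/[Al](C)C)C(C)(C)CCC1 | intermediate
17 | lithium butyl(dimethyl)[(1E)-2-methyl-4-(2,6,6-trimethylcyclohex-1-en-1-yl)but-1-en-1-yl]alanate (not isolated) | [Li+].CCCC[Al-](C)(C)/C=C(\C)CCC1=C(C)CCCC1(C)C | intermediate
18 | (3E)-4-methyl-6-(2,6,6-trimethylcyclohex-1-en-1-yl)hex-3-en-1-ol | CC1=C(CC/C(C)=C/CCO)C(C)(C)CCC1 | intermediate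
19 | 2-[(3E)-6-iodo-3-methylhex-3-en-1-yl]-1,3,3-trimethylcyclohex-1-ene | CC1=C(CC/C(C)=C/CCI)C(C)(C)CCC1 | intermediate
20 | ethyl 2-[bis(2-methylphenoxy)phosphoryl]acetate | CCOC(=O)CP(=O)(Oc1ccccc1C)Oc1ccccc1C | starting material
21 | ethyl (5E)-2-[bis(2-methylphenoxy)phosphoryl]-6-methyl-8-(2,6,6-trimethylcyclohex-1-en-1-yl)oct-5-enoate (racemic at C2) | CCOC(=O)C(CC/C=C(\C)CCC1=C(C)CCCC1(C)C)P(=O)(Oc1ccccc1C)Oc1ccccc1C | intermediate
22 | ethyl (2Z,5R)-5-[(tert-butyldimethylsilyl)oxy]-2-[(3E)-4-methyl-6-(2,6,6-trimethylcyclohex-1-en-1-yl)hex-3-en-1-yl]-5-[(3R)-5-oxooxolan-3-yl]pent-2-enoate | CCOC(=O)/C(CC/C=C(\C)CCC1=C(C)CCCC1(C)C)=C\C[C@@H](O[Si](C)(C)C(C)(C)C)[C@H]2COC(=O)C2 | intermediate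
23 | ethyl (2Z,5R)-5-hydroxy-2-[(3E)-4-methyl-6-(2,6,6-trimethylcyclohex-1-en-1-yl)hex-3-en-1-yl]-5-[(3R)-5-oxooxolan-3-yl]pent-2-enoate (not isolated) | CCOC(=O)/C(CC/C=C(\C)CCC1=C(C)CCCC1(C)C)=C\C[C@@H](O)[C@H]2COC(=O)C2 | intermediate
24 | (6R)-3-[(3E)-4-methyl-6-(2,6,6-trimethylcyclohex-1-en-1-yl)hex-3-en-1-yl]-6-[(3R)-5-oxooxolan-3-yl]-5,6-dihydro-2H-pyran-2-one | CC1=C(CC/C(C)=C/CCC2=CC[C@H]([C@H]3COC(=O)C3)OC2=O)C(C)(C)CCC1 | target

**Step count**

Total step count: 13.
Longest linear sequence: 9 steps (steps 1 to 7, then 12 and 13, from 3,3-diethoxypropan-1-ol). The ring A branch (steps 8 to 11) is 4 steps and joins at step 12.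

**Steps most likely to fail**

1. Step 6 (key step). What may go wrong:
   - reductive 1,3-elimination of the bromo chloride to a cyclopropane;
   - hydrodebromination;
   - translocation of the primary radical by 1,5-hydrogen transfer from the acetal C–H;
   - halide exchange that blurs the difference between the two arms and so erodes the configuration at C4'.

   Fallback: it sets out from silyl ether 6 and returns at lactone 11. Hydroboration of the vinyl group of 6 with 9-BBN and oxidation with NaBO3·4H2O should give (3S,4R)-4-[(tert-butyldimethylsilyl)oxy]-3-(chloromethyl)-6,6-diethoxyhexan-1-ol F1. Buffered oxidation (TEMPO, NaOCl, NaClO2, pH 6.7) should give chloro acid 10, this time isolated, and K2CO3 in DMF at 50 °C should close it to 11 by the same carboxylate displacement. In this variant the lactone carbonyl carbon comes from the vinyl group and not from CO2, and steps 4 and 5 are not needed.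

2. Step 1. What may go wrong:
   - β-elimination of ethanol from the transient aldehyde;
   - transacetalisation of the primary hydroxyl onto the acetal;
   - insufficient anti or enantio selectivity with this β-acetal substrate.

   Fallback: it sets out from alcohol 1 and returns at diol 4. Parikh–Doering oxidation of 1 gives aldehyde 3, here isolated. An Evans syn-aldol reaction with the boron dienolate of commercial (S)-4-benzyl-3-[(E)-but-2-enoyl]-1,3-oxazolidin-2-one (Bu2BOTf, Et3N, CH2Cl2, −78 °C, reaction at the α-carbon) should give (4S)-4-benzyl-3-[(2S,3R)-2-ethenyl-5,5-diethoxy-3-hydroxypentanoyl]-1,3-oxazolidin-2-one F2. Reductive removal of the auxiliary with LiBH4 (THF, MeOH, 0 °C) should then give 4; the Evans syn relationship across the carbonyl chain is the same relative configuration as the anti relationship drawn through the vinyl group.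

3. Step 12. What may go wrong:
   - erosion of Z selectivity with the α-branched phosphonate;
   - β-elimination of silanol from aldehyde 12 under the basic conditions.

   Fallback: it sets out from lactone 11 and iodide 19 and returns at target 24, closing ring B by an intramolecular olefination in which the ring enforces the cis alkene.
   - HF·pyridine should free (4R)-4-[(1R)-3,3-diethoxy-1-hydroxypropyl]oxolan-2-one F3 from 11.
   - Iodide 19 alkylates triethyl phosphonoacetate (NaH, DMF) to ethyl (5E)-2-(diethoxyphosphoryl)-6-methyl-8-(2,6,6-trimethylcyclohex-1-en-1-yl)oct-5-enoate F4, and LiOH in THF/H2O should give (5E)-2-(diethoxyphosphoryl)-6-methyl-8-(2,6,6-trimethylcyclohex-1-en-1-yl)oct-5-enoic acid F5.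
   - Esterification of F3 with F5 (DCC, DMAP cat., CH2Cl2, 0 °C) should give (1R)-3,3-diethoxy-1-[(3R)-5-oxooxolan-3-yl]propyl (5E)-2-(diethoxyphosphoryl)-6-methyl-8-(2,6,6-trimethylcyclohex-1-en-1-yl)oct-5-enoate F6.
   - PPTS in wet acetone should unmask (1R)-3-oxo-1-[(3R)-5-oxooxolan-3-yl]propyl (5E)-2-(diethoxyphosphoryl)-6-methyl-8-(2,6,6-trimethylcyclohex-1-en-1-yl)oct-5-enoate F7.
   - Masamune–Roush conditions (LiCl, iPr2NEt, MeCN, rt, high dilution) should close ring B by intramolecular Horner–Wadsworth–Emmons reaction to give 24.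

**Further compounds**

F1 | step 6 | (3S,4R)-4-[(tert-butyldimethylsilyl)oxy]-3-(chloromethyl)-6,6-diethoxyhexan-1-ol | CCOC(OCC)C[C@@H](O[Si](C)(C)C(C)(C)C)[C@@H](CCl)CCO
F2 | step 1 | (4S)-4-benzyl-3-[(2S,3R)-2-ethenyl-5,5-diethoxy-3-hydroxypentanoyl]-1,3-oxazolidin-2-one | CCOC(OCC)C[C@@H](O)[C@@H](C(=O)N1[C@@H](Cc2ccccc2)COC1=O)C=C
F3 | step 12 | (4R)-4-[(1R)-3,3-diethoxy-1-hydroxypropyl]oxolan-2-one | CCOC(OCC)C[C@@H](O)[C@H]1COC(=O)C1
F4 | step 12 | ethyl (5E)-2-(diethoxyphosphoryl)-6-methyl-8-(2,6,6-trimethylcyclohex-1-en-1-yl)oct-5-enoate | CCOC(=O)C(CC/C=C(\C)CCC1=C(C)CCCC1(C)C)P(=O)(OCC)OCC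
F5 | step 12 | (5E)-2-(diethoxyphosphoryl)-6-methyl-8-(2,6,6-trimethylcyclohex-1-en-1-yl)oct-5-enoic acid | OC(=O)C(CC/C=C(\C)CCC1=C(C)CCCC1(C)C)P(=O)(OCC)OCC
F6 | step 12 | (1R)-3,3-diethoxy-1-[(3R)-5-oxooxolan-3-yl]propyl (5E)-2-(diethoxyphosphoryl)-6-methyl-8-(2,6,6-trimethylcyclohex-1-en-1-yl)oct-5-enoate | CCOC(OCC)C[C@@H](OC(=O)C(CC/C=C(\C)CCC1=C(C)CCCC1(C)C)P(=O)(OCC)OCC)[C@H]2COC(=O)C2
F7 | step 12 | (1R)-3-oxo-1-[(3R)-5-oxooxolan-3-yl]propyl (5E)-2-(diethoxyphosphoryl)-6-methyl-8-(2,6,6-trimethylcyclohex-1-en-1-yl)oct-5-enoate | O=CC[C@@H](OC(=O)C(CC/C=C(\C)CCC1=C(C)CCCC1(C)C)P(=O)(OCC)OCC)[C@H]2COC(=O)C2
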